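**Retrosynthetic overview**

1. Numbering of the core: C1 (allyl bridgehead), C2=C3(OMe), C4 (OAc), C5 (OMe bridgehead), C6 (aryl), C7 (Me), C8 (bridging C=O). The strategy rests on the ring C1–C2–C3–C4–C5–C8, which carries oxygen on C3, C4, C5 and C8 and is a dearomatised tetraoxygenated benzene with the allyl-bearing C1 para to the C4 oxygen. The C5–C6 bond beside C8=O is what a 1,3 O-to-C shift of a C8–O–C6 benzylic aryl ether would leave.
2. The 4,8-dione is therefore an isomer of a flat 6-allyloxy-2-aryl-3-methyl-2,3-dihydrobenzofuran. The key disconnection forms C1–allyl and C5–C6 and breaks O4–allyl and O8–C6 in one flask.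
3. The C4 acetate comes last, by 1,2-reduction of the C4 enone and SN2 inversion with acetate.
4. The dihydrobenzofuran comes from an Ullmann C8–O closure of a bromo alcohol. That alcohol is made by dynamic-kinetic-resolution hydrogenation of an α-aryl ketone, which is assembled by Pd α-arylation of a bought propiophenone with a bought bromophenol.
5. Ring order: both arenes are bought; the dihydrofuran ring is closed first as a temporary scaffold; in the key step the oxygenated arene becomes the six-membered carbocycle, the furan opens, and the cyclopentanone ring closes last.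

Key step: step 8

Remark: 4-bromo-2,6-dimethoxyphenol is taken as a catalogue compound. Benzofuran atoms C3a/C4/C5/C6/C7/C7a/C2/C3 of compounds 7–13 become C1/C2/C3/C4/C5/C8/C6/C7 of the bicyclic core.

**Route**

Step 1
Reactants: 1 4-bromo-2,6-dimethoxyphenol
Product: 2 5-bromo-1,3-dimethoxy-2-(methoxymethoxy)benzene
Conditions: MOMCl, i-Pr2NEt, CH2Cl2, 0 °C → rt
Reagents that add atoms: chloromethyl methyl ether COCCl
Why: Williamson-type O-alkylation of the phenoxide gives the MOM acetal, which should mask the phenol through the basic steps 2, 4 and 5 and can later be removed without touching the aryl methyl ethers.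

Step 2
Reactants: 2 5-bromo-1,3-dimethoxy-2-(methoxymethoxy)benzene; 3 1-(3,4-dimethoxyphenyl)propan-1-one
Product: 4 racemic 2-[3,5-dimethoxy-4-(methoxymethoxy)phenyl]-1-(3,4-dimethoxyphenyl)propan-1-one
Conditions: Pd2(dba)3 (2 mol%), Xantphos (4 mol%), NaOt-Bu, toluene, 80 °C
Reagents that add atoms: none
Why: In this Buchwald–Hartwig–Miura ketone α-arylation under zerovalent palladium catalysis, the sodium enolate of 3 (one enolisable site only) should couple at the unhindered C–Br bond of 2, and the more acidic product rests as its enolate, which suppresses a second arylation; the new stereocentre is formed racemic on purpose.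

Step 3
Reactants: 4 racemic 2-[3,5-dimethoxy-4-(methoxymethoxy)phenyl]-1-(3,4-dimethoxyphenyl)propan-1-one
Product: 5 racemic 2-[2-bromo-3,5-dimethoxy-4-(methoxymethoxy)phenyl]-1-(3,4-dimethoxyphenyl)propan-1-one
Conditions: NBS (1.05 equiv), MeCN, 0 °C → rt, dark
Reagents that add atoms: N-bromosuccinimide O=C1CCC(=O)N1Br
Why: In this electrophilic aromatic bromination the trioxygenated ring is far more electron-rich than the acyl-deactivated veratroyl ring and its two free positions are equivalent, so one equivalent of NBS under ionic conditions should place bromine ortho to the side chain without benzylic or α-keto bromination.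

Step 4
Reactants: 5 racemic 2-[2-bromo-3,5-dimethoxy-4-(methoxymethoxy)phenyl]-1-(3,4-dimethoxyphenyl)propan-1-one
Product: 6 (1S,2S)-2-[2-bromo-3,5-dimethoxy-4-(methoxymethoxy)phenyl]-1-(3,4-dimethoxyphenyl)propan-1-ol
Conditions: H2 (10 atm), RuCl2[(R)-xylbinap][(R)-daipen] (1 mol%), t-BuOK (0.2 equiv), i-PrOH/THF, 30 °C
Reagents that add atoms: none
Why: In this Noyori bifunctional hydrogenation run as a dynamic kinetic resolution, t-BuOK should racemise the acidic α-centre through the enolate faster than reduction, while the divalent ruthenium catalyst reduces the (2S)-ketone preferentially with Felkin–Anh-type hydride delivery, so that the 1,2-like (1S,2S) alcohol is expected, the sense at C1 following the usual correlation of the (R)-diphosphine/(R)-diamine pair with (S)-aryl carbinols of this substitution pattern.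

Step 5
Reactants: 6 (1S,2S)-2-[2-bromo-3,5-dimethoxy-4-(methoxymethoxy)phenyl]-1-(3,4-dimethoxyphenyl)propan-1-ol
Product: 7 (2S,3S)-2-(3,4-dimethoxyphenyl)-5,7-dimethoxy-6-(methoxymethoxy)-3-methyl-2,3-dihydrobenzofuran
Conditions: CuI (10 mol%), 3,4,7,8-tetramethyl-1,10-phenanthroline (20 mol%), Cs2CO3, toluene, 110 °C
Reagents that add atoms: none
Why: In this intramolecular Ullmann-type C–O coupling under monovalent copper catalysis the alkoxide should displace the neighbouring aryl bromide in a five-membered ring closure, and since no bond at either stereocentre is broken the (1S,2S) alcohol maps onto the 2,3-trans (2S,3S) dihydrobenzofuran.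

Step 6
Reactants: 7 (2S,3S)-2-(3,4-dimethoxyphenyl)-5,7-dimethoxy-6-(methoxymethoxy)-3-methyl-2,3-dihydrobenzofuran
Product: 8 (2S,3S)-2-(3,4-dimethoxyphenyl)-5,7-dimethoxy-3-methyl-2,3-dihydrobenzofuran-6-ol
Conditions: HCl (cat.), MeOH, rt
Reagents that add atoms: none
Why: Acid-catalysed acetal exchange should remove the MOM group as dimethoxymethane while the aryl methyl ethers stay inert, and if the veratryl-stabilised C2–O bond ionised reversibly it would close again to the more stable trans isomer, with C3 untouched.

Step 7
Reactants: 8 (2S,3S)-2-(3,4-dimethoxyphenyl)-5,7-dimethoxy-3-methyl-2,3-dihydrobenzofuran-6-ol; 9 allyl bromide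
Product: 10 (2S,3S)-6-(allyloxy)-2-(3,4-dimethoxyphenyl)-5,7-dimethoxy-3-methyl-2,3-dihydrobenzofuran
Conditions: K2CO3, acetone, 50 °C
Reagents that add atoms: none
Why: Williamson O-allylation of the phenoxide (SN2 at a primary allylic bromide) should be clean because both ortho positions carry OMe, so C-allylation is not available.

Step 8
Reactants: 10 (2S,3S)-6-(allyloxy)-2-(3,4-dimethoxyphenyl)-5,7-dimethoxy-3-methyl-2,3-dihydrobenzofuran
Product: 14 (1S,5R,6S,7R)-1-allyl-6-(3,4-dimethoxyphenyl)-3,5-dimethoxy-7-methylbicyclo[3.2.1]oct-2-ene-4,8-dione, via C3-allyl ortho-dienone 11 (not isolated), via C5-allyl ortho-dienone 12 (not isolated), via C1-allyl para-dienone 13 (not isolated)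
Conditions: Me2AlCl (2.2 equiv), CH2Cl2, −78 → −20 °C; aq. KNaC4H4O6 (potassium sodium tartrate)
Reagents that add atoms: none
Why: Proposed new method: Me2AlCl held between the allyl ether oxygen and a flanking OMe group should make that oxygen oxonium-like and trigger a charge-accelerated [3,3] shift of the allyl group to an OMe-blocked ortho carbon (C3 in 11 or C5 in 12), a second [3,3] shift (Cope) should pass it on to the para carbon C1 to give the O4-aluminated cross-conjugated dienone 13, and in 13 the ring oxygen on C8 is part of a metal-bound vinylogous ester, so its bond to the veratryl-substituted C6 should ionise and the diketonate carbon C5 should recapture the cation. The closest known reaction types are the Lewis-acid para-Claisen rearrangement (Claisen then Cope) of allyl 2,6-disubstituted aryl ethers and the acid-mediated rearrangement of 3a-allyl hydrobenzofuranoid neolignans to bicyclo[3.2.1]octanoids; what is unproven is their coupling in one flask, in which the dearomatised dienone 13, uphill from 10, has to be drained by the C–C closure and by chelation of the 1,3-dione product to aluminium. The cyclopentanone ring C1–C7–C6–C5–C8 closes in a 5-(enolexo)-exo-trig mode (aluminium enolate C4=C5 onto the cationic C6), the six-membered carbocycle is the former arene, and the dihydrofuran ring opens. C1 is set by suprafacial delivery of the allyl group to the ring face anti to the neighbouring C7 methyl group, C5 follows by constraint because the tether hangs from C1 and reaches C5 only on its own face, and C6 is re-set from the planar cation with the aryl group exo and trans to the endo methyl group, so its earlier configuration is irrelevant. The step needs the para terminus, one face at C1 and C- rather than O-recapture: both ortho carbons carry OMe so that every ortho-dienone can only return to 10 or move on to C1, the C7 methyl group screens one face, O-recapture merely regenerates 13, and the electron-rich veratryl group should make ionisation faster than a dienone–phenol 1,2-allyl shift to C2.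

Step 9
Reactants: 14 (1S,5R,6S,7R)-1-allyl-6-(3,4-dimethoxyphenyl)-3,5-dimethoxy-7-methylbicyclo[3.2.1]oct-2-ene-4,8-dione
Product: 15 (1S,4R,5S,6S,7R)-1-allyl-6-(3,4-dimethoxyphenyl)-4-hydroxy-3,5-dimethoxy-7-methylbicyclo[3.2.1]oct-2-en-8-one
Conditions: NaBH4, CeCl3·7H2O, MeOH, −78 → −40 °C
Reagents that add atoms: none
Why: In this Luche 1,2-reduction the cerium-activated enone carbonyl C4 should be reduced in preference to the C8 ketone, which is shielded by two quaternary bridgeheads and the exo aryl group, and hydride is expected to enter from the open face on the side of the flat C8 carbonyl bridge (the other face is screened by the endo hydrogen on C6), which places the hydroxyl group on the side of the C6–C7 bridge (4R).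

Step 10
Reactants: 15 (1S,4R,5S,6S,7R)-1-allyl-6-(3,4-dimethoxyphenyl)-4-hydroxy-3,5-dimethoxy-7-methylbicyclo[3.2.1]oct-2-en-8-one
Product: 16 (1S,4S,5S,6S,7R)-4-acetoxy-1-allyl-6-(3,4-dimethoxyphenyl)-3,5-dimethoxy-7-methylbicyclo[3.2.1]oct-2-en-8-one (CNP0221003.1)
Conditions: PPh3, DIAD, AcOH, THF, 0 °C → rt
Reagents that add atoms: acetic acid CC(=O)O
Why: In this Mitsunobu esterification the alkoxyphosphonium ion of the allylic alcohol should be displaced by acetate in an SN2 step from the open face on the C8 side, which inverts C4 to the required 4S acetate, and elimination is excluded because C5 is quaternary and C3 is sp2.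

**Compound list**

1 | 4-bromo-2,6-dimethoxyphenol | Oc1c(OC)cc(Br)cc1OC | starting material
2 | 5-bromo-1,3-dimethoxy-2-(methoxymethoxy)benzene | COCOc1c(OC)cc(Br)cc1OC | intermediate
3 | 1-(3,4-dimethoxyphenyl)propan-1-one | CCC(=O)c1ccc(OC)c(OC)c1 | starting material
4 | racemic 2-[3,5-dimethoxy-4-(methoxymethoxy)phenyl]-1-(3,4-dimethoxyphenyl)propan-1-one | COCOc1c(OC)cc(cc1OC)C(C)C(=O)c1ccc(OC)c(OC)c1 | intermediate
5 | racemic 2-[2-bromo-3,5-dimethoxy-4-(methoxymethoxy)phenyl]-1-(3,4-dimethoxyphenyl)propan-1-one | COCOc1c(OC)cc(c(Br)c1OC)C(C)C(=O)c1ccc(OC)c(OC)c1 | intermediate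
6 | (1S,2S)-2-[2-bromo-3,5-dimethoxy-4-(methoxymethoxy)phenyl]-1-(3,4-dimethoxyphenyl)propan-1-ol | COCOc1c(OC)cc(c(Br)c1OC)[C@H](C)[C@H](O)c1ccc(OC)c(OC)c1 | intermediate
7 | (2S,3S)-2-(3,4-dimethoxyphenyl)-5,7-dimethoxy-6-(methoxymethoxy)-3-methyl-2,3-dihydrobenzofuran (2,3-trans) | COCOc1c(OC)cc2c(c1OC)O[C@H](c1ccc(OC)c(OC)c1)[C@H]2C | intermediate
8 | (2S,3S)-2-(3,4-dimethoxyphenyl)-5,7-dimethoxy-3-methyl-2,3-dihydrobenzofuran-6-ol | Oc1c(OC)cc2c(c1OC)O[C@H](c1ccc(OC)c(OC)c1)[C@H]2C | intermediate
9 | allyl bromide | C=CCBr | starting material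
10 | (2S,3S)-6-(allyloxy)-2-(3,4-dimethoxyphenyl)-5,7-dimethoxy-3-methyl-2,3-dihydrobenzofuran | C=CCOc1c(OC)cc2c(c1OC)O[C@H](c1ccc(OC)c(OC)c1)[C@H]2C | intermediate
11 | (2S,3S,5R)-5-allyl-2-(3,4-dimethoxyphenyl)-5,7-dimethoxy-3-methyl-2,3-dihydrobenzofuran-6(5H)-one (C3-allyl ortho-dienone, allyl anti to the 3-methyl group) | C=CC[C@@]1(OC)C=C2[C@H](C)[C@@H](c3ccc(OC)c(OC)c3)OC2=C(OC)C1=O | intermediate
12 | (2S,3S,7S)-7-allyl-2-(3,4-dimethoxyphenyl)-5,7-dimethoxy-3-methyl-2,3-dihydrobenzofuran-6(7H)-one (C5-allyl ortho-dienone, allyl anti to the 3-methyl group) | C=CC[C@@]1(OC)C(=O)C(OC)=CC2=C1O[C@H](c1ccc(OC)c(OC)c1)[C@H]2C | intermediate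
13 | (2S,3S,3aS)-3a-allyl-2-(3,4-dimethoxyphenyl)-5,7-dimethoxy-3-methyl-3,3a-dihydrobenzofuran-6(2H)-one (C1-allyl para-dienone, allyl trans to the 3-methyl group) | C=CC[C@]12C=C(OC)C(=O)C(OC)=C1O[C@H](c1ccc(OC)c(OC)c1)[C@H]2C | intermediate
14 | (1S,5R,6S,7R)-1-allyl-6-(3,4-dimethoxyphenyl)-3,5-dimethoxy-7-methylbicyclo[3.2.1]oct-2-ene-4,8-dione (aryl exo, methyl endo) | C=CC[C@]12C=C(OC)C(=O)[C@](OC)(C1=O)[C@H](c1ccc(OC)c(OC)c1)[C@H]2C | intermediate
15 | (1S,4R,5S,6S,7R)-1-allyl-6-(3,4-dimethoxyphenyl)-4-hydroxy-3,5-dimethoxy-7-methylbicyclo[3.2.1]oct-2-en-8-one (OH on the side of the C6–C7 bridge) | C=CC[C@]12C=C(OC)[C@@H](O)[C@](OC)(C1=O)[C@H](c1ccc(OC)c(OC)c1)[C@H]2C | intermediate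
16 | (1S,4S,5S,6S,7R)-4-acetoxy-1-allyl-6-(3,4-dimethoxyphenyl)-3,5-dimethoxy-7-methylbicyclo[3.2.1]oct-2-en-8-one (OAc on the side of the C8 bridge), CNP0221003.1 | C=CC[C@]12C=C(OC)[C@H](OC(C)=O)[C@](OC)(C1=O)[C@H](c1ccc(OC)c(OC)c1)[C@H]2C | target

Total step count: 10
Longest linear sequence: 10 steps (1 to 16)

**Steps most likely to fail**

Step 8 (Proposed new method). The Lewis acid may ionise the benzylic aryl ether of 10 before the allyl relay starts, with proton loss from C7 and irreversible ring opening. The flux may also stall because the aromatic ether is the thermodynamic sink, or a dienone–phenol 1,2-allyl shift may overtake the heterolysis. The fallback uses known chemistry, sets out from phenol 8 and comes back at dione 14. Oxidative dearomatisation of 8 with PhI(OAc)2 (trivalent iodine) and allyltrimethylsilane in (CF3)2CHOH at −20 °C, an oxidative Hosomi–Sakurai para-allylation of a para-alkyl phenol, should deliver the allyl group anti to the 3-methyl group and give the C1-allyl para-dienone 13, this time isolated. Treatment of 13 with catalytic Me3SiOTf in CH2Cl2 at −78 → 0 °C, the acid-mediated hydrobenzofuranoid-to-bicyclo[3.2.1]octanoid rearrangement, should then give 14. No compound outside the compound list is made (F0).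

Step 10. The SN2 displacement at C4 may be too slow because C4 is flanked by the quaternary C5. The alkoxyphosphonium ion could then be diverted to SN2′ entry of acetate at C2 or to a retentive acyloxyphosphonium pathway. The fallback sets out from alcohol 15 and comes back at 16. Tf2O and pyridine in CH2Cl2 at −20 °C should give the isolated (1S,4R,5S,6S,7R)-1-allyl-6-(3,4-dimethoxyphenyl)-3,5-dimethoxy-7-methyl-8-oxobicyclo[3.2.1]oct-2-en-4-yl trifluoromethanesulfonate F1, stabilised against ionisation by the electron-poor C5. Displacement with tetrabutylammonium acetate in toluene at rt, as in the inversion of hindered equatorial carbohydrate triflates, should give 16 directly.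

Step 4. Racemisation of the crowded α-centre may be slower than hydrogenation, so that the dynamic resolution is incomplete and the enantiomeric purity at C7 is eroded, or the hindered ketone may be reduced only sluggishly. The fallback sets out from racemic ketone 5 and comes back at 6. A Corey–Bakshi–Shibata reduction with 2-methyl-CBS-oxazaborolidine (10 mol%, the enantiomer that gives 1S) and BH3·SMe2 in THF at −20 °C should reduce both enantiomers of 5 under reagent control to (1S) carbinols. These are 6 and its C2 epimer, (1S,2R)-2-[2-bromo-3,5-dimethoxy-4-(methoxymethoxy)phenyl]-1-(3,4-dimethoxyphenyl)propan-1-ol F2. The two diastereomers should be separable by chromatography, and 6 then continues in step 5.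

Further compounds
F0 | step 8 | none | none
F1 | step 10 | (1S,4R,5S,6S,7R)-1-allyl-6-(3,4-dimethoxyphenyl)-3,5-dimethoxy-7-methyl-8-oxobicyclo[3.2.1]oct-2-en-4-yl trifluoromethanesulfonate | C=CC[C@]12C=C(OC)[C@@H](OS(=O)(=O)C(F)(F)F)[C@](OC)(C1=O)[C@H](c1ccc(OC)c(OC)c1)[C@H]2C
F2 | step 4 | (1S,2R)-2-[2-bromo-3,5-dimethoxy-4-(methoxymethoxy)phenyl]-1-(3,4-dimethoxyphenyl)propan-1-ol | COCOc1c(OC)cc(c(Br)c1OC)[C@@H](C)[C@H](O)c1ccc(OC)c(OC)c1
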